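**Plan**

- Retrosynthesis: the free hydroxyls are unmasked last (the 3-O-aroyl ester and two MOM ethers). Ring C is then cut at C2–C3 and at O1–C2, giving a ring A ketone whose O1 and C3 oxygens both carry a 4-prenyloxybenzoyl group.
- Enabling feature: in ring C, C2 bears ring B and C3 bears oxygen next to the C4 ketone, while O1 is a ring A phenol oxygen ortho to C4. An aroyl ester on O1 can therefore pass C2 and ring B to the C3 enolate through a six-membered transition structure, while a second, identical ester masks O3.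
- Earlier cuts: the two ester C–O bonds, the C4–C4a aryl–ketone bond (ortho-lithiation and Weinreb acylation), the O1–C8a bond (Baeyer–Villiger oxidation of an aldehyde made from methyl 4-O-methylgallate) and the prenyl ether of the ring B acid.
- Forward order: ring A is bought. Its oxygens are differentiated (MOM on the future O5 and O7, benzyl on the future O1), the two-carbon ketol chain is attached, both hydroxyls are aroylated, ring C closes in the key step with ring B arriving in the acyl group, and the protecting groups are then removed.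
- Stereochemistry: the target has no stereocentre and no stereogenic double bond; the sp3 centres that appear at C2 and C3 during ring closure are erased by dehydration.

Key step: step 11

Assumption: all numbered starting materials, including the Weinreb amide used in step 6, are catalogue chemicals.

**Route**

Step 1
Reactants: 1 methyl 3,5-dihydroxy-4-methoxybenzoate
Product: 2 methyl 4-methoxy-3,5-bis(methoxymethoxy)benzoate
Conditions: NaH, MOMCl, DMF, 0 °C to rt
Reagents that add atoms: chloromethyl methyl ether, COCCl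
Why: Williamson-type O-alkylation of both phenoxides with the reactive α-chloro ether should give the bis-acetal, and the methyl ester is inert to NaH at this temperature.

Step 2
Reactants: 2 methyl 4-methoxy-3,5-bis(methoxymethoxy)benzoate
Product: 3 [4-methoxy-3,5-bis(methoxymethoxy)phenyl]methanol
Conditions: LiAlH4, THF, 0 °C; aqueous work-up
Reagents that add atoms: none
Why: Hydride reduction of an aryl ester to the benzylic alcohol is standard, and aryl MOM ethers do not react with LiAlH4.

Step 3
Reactants: 3 [4-methoxy-3,5-bis(methoxymethoxy)phenyl]methanol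
Product: 4 4-methoxy-3,5-bis(methoxymethoxy)benzaldehyde
Conditions: MnO2, CH2Cl2, rt
Reagents that add atoms: none
Why: Benzylic alcohol oxidation on MnO2 stops at the aldehyde under neutral conditions that leave the acetals intact.

Step 4
Reactants: 4 4-methoxy-3,5-bis(methoxymethoxy)benzaldehyde
Product: 6 4-methoxy-3,5-bis(methoxymethoxy)phenol, via aryl formate 5 (not isolated)
Conditions: mCPBA, CH2Cl2, 0 °C to rt; NaHCO3 wash; then K2CO3 (cat.), MeOH, rt
Reagents that add atoms: 3-chloroperoxybenzoic acid, OOC(=O)c1cccc(Cl)c1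
Why: In this Baeyer–Villiger (Dakin-type) oxidation the electron-rich trialkoxyaryl group should migrate in preference to hydride, and mild methanolysis of the formate frees the phenol oxygen that later becomes O1.

Step 5
Reactants: 6 4-methoxy-3,5-bis(methoxymethoxy)phenol
Product: 7 5-(benzyloxy)-2-methoxy-1,3-bis(methoxymethoxy)benzene
Conditions: BnBr, K2CO3, DMF, rt
Reagents that add atoms: benzyl bromide, BrCc1ccccc1
Why: Williamson etherification marks the future O1 with a group that differs from the MOM ethers and can be removed by hydrogenolysis before any alkene is present.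

Step 6
Reactants: 7 5-(benzyloxy)-2-methoxy-1,3-bis(methoxymethoxy)benzene; 8 2-(benzyloxy)-N-methoxy-N-methylacetamide
Product: 10 2-(benzyloxy)-1-[6-(benzyloxy)-3-methoxy-2,4-bis(methoxymethoxy)phenyl]ethan-1-one, via aryllithium 9 (not isolated)
Conditions: n-BuLi, THF, 0 °C; then 8, −78 to 0 °C; aq. NH4Cl
Reagents that add atoms: none
Why: Directed ortho-metalation should occur at one of the two symmetry-equivalent ring positions flanked by the MOM ether (a strong director) and the benzyloxy group, and Weinreb amide acylation stops at the ketone because the chelated tetrahedral adduct survives until quench.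

Step 7
Reactants: 10 2-(benzyloxy)-1-[6-(benzyloxy)-3-methoxy-2,4-bis(methoxymethoxy)phenyl]ethan-1-one
Product: 11 2-hydroxy-1-[6-hydroxy-3-methoxy-2,4-bis(methoxymethoxy)phenyl]ethan-1-one
Conditions: H2 (1 atm), 10% Pd/C, EtOAc, rt
Reagents that add atoms: none
Why: Hydrogenolysis cleaves both benzyl ethers, while the MOM ethers and the hindered, hydrogen-bonded aryl ketone should stay untouched.

Step 8
Reactants: 12 methyl 4-hydroxybenzoate; 13 1-bromo-3-methylbut-2-ene
Product: 14 methyl 4-(3-methylbut-2-enyloxy)benzoate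
Conditions: K2CO3, acetone, reflux
Reagents that add atoms: none
Why: Williamson etherification of the phenoxide at the primary allylic carbon (SN2) gives the linear prenyl ether.

Step 9
Reactants: 14 methyl 4-(3-methylbut-2-enyloxy)benzoate
Product: 15 4-(3-methylbut-2-enyloxy)benzoic acid
Conditions: LiOH, THF/MeOH/H2O, 40 °C; then 1 M HCl, 0 °C, to pH 3
Reagents that add atoms: lithium hydroxide (hydroxide oxygen), [Li+].[OH-]
Why: Ester saponification leaves the ether alone, and brief cold acidification should precipitate the acid before the prenyl ether can react.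

Step 10
Reactants: 11 2-hydroxy-1-[6-hydroxy-3-methoxy-2,4-bis(methoxymethoxy)phenyl]ethan-1-one; 15 4-(3-methylbut-2-enyloxy)benzoic acid
Product: 16 4-methoxy-3,5-bis(methoxymethoxy)-2-{2-[4-(3-methylbut-2-enyloxy)benzoyloxy]acetyl}phenyl 4-(3-methylbut-2-enyloxy)benzoate
Conditions: 15 (2.4 equiv), DCC, DMAP (cat.), CH2Cl2, 0 °C to rt
Reagents that add atoms: none
Why: Steglich esterification acylates both the phenol and the primary ketol hydroxyl under neutral conditions, so no HCl is generated that could add to the prenyl double bond.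

Step 11
Reactants: 16 4-methoxy-3,5-bis(methoxymethoxy)-2-{2-[4-(3-methylbut-2-enyloxy)benzoyloxy]acetyl}phenyl 4-(3-methylbut-2-enyloxy)benzoate
Product: 19 6-methoxy-5,7-bis(methoxymethoxy)-2-[4-(3-methylbut-2-enyloxy)phenyl]-4-oxo-4H-chromen-3-yl 4-(3-methylbut-2-enyloxy)benzoate, via 1,3-diketone 17 (not isolated), via 2-hydroxyflavanone hemiketal 18 (not isolated)
Conditions: LiN(SiMe3)2 (2.5 equiv), THF, −78 to 0 °C; then AcOH (excess), 50 °C
Reagents that add atoms: none
Why: LiN(SiMe3)2 deprotonates the CH2 between the ketone and the ω-ester oxygen (the future C3); the enolate carbon adds through a six-membered transition structure to the carbonyl of the phenolic ester on O1, and collapse of the tetrahedral intermediate forms C2–C3 and releases the O1 phenoxide, giving diketone 17. This is the Baker–Venkataraman rearrangement as known for 2-aroyloxy-ω-aroyloxyacetophenones, which lead to 3-aroyloxyflavones. On acidification the O1 phenol adds to the new C2 carbonyl (6-exo-trig) to give hemiketal 18, and loss of water, helped by the 4-alkoxyphenyl group on C2, converts ring C into the 4-pyranone. No stereocentre survives, because the sp3 centres at C2 and C3 of 17 and 18 are removed by the dehydration. The enolate should attack the O1 ester and not its own ω-ester, since C-attack on the latter would need a three-membered ring and the aryloxide is the better leaving group; the regiochemistry is fixed because O1 is the only ring A oxygen that carries an acyl group, O5 having been a MOM ether since step 1 while O1 sits on the carbon that once bore the ester group of 1. Acetic acid at 50 °C is too weak to ionise the prenyl ethers or to cleave the aryl MOM ethers.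

Step 12
Reactants: 19 6-methoxy-5,7-bis(methoxymethoxy)-2-[4-(3-methylbut-2-enyloxy)phenyl]-4-oxo-4H-chromen-3-yl 4-(3-methylbut-2-enyloxy)benzoate
Product: 21 5,7-dihydroxy-6-methoxy-2-[4-(3-methylbut-2-enyloxy)phenyl]-4-oxo-4H-chromen-3-yl 4-(3-methylbut-2-enyloxy)benzoate, via bis(trimethylsilyl) ether 20 (not isolated)
Conditions: Me3SiOTf, 2,2'-bipyridyl, MeCN, 0 °C to rt; then H2O
Reagents that add atoms: none
Why: The silyl triflate–bipyridyl acetal cleavage converts aryl MOM ethers into aryl trimethylsilyl ethers that hydrolyse on aqueous work-up; bipyridyl traps the methoxymethyl cation and any triflic acid, so no protic acid is present to ionise the acid-labile prenyl ethers, which methanolic HCl would endanger.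

Step 13
Reactants: 21 5,7-dihydroxy-6-methoxy-2-[4-(3-methylbut-2-enyloxy)phenyl]-4-oxo-4H-chromen-3-yl 4-(3-methylbut-2-enyloxy)benzoate
Product: 22 3,5,7-trihydroxy-6-methoxy-2-[4-(3-methylbut-2-enyloxy)phenyl]-4H-chromen-4-one
Conditions: K2CO3 (0.5 equiv), MeOH/THF, 0 °C to rt, argon; then aq. NH4Cl
Reagents that add atoms: none
Why: Base-catalysed methanolysis (transesterification) of the activated enol ester frees the 3-hydroxyl under conditions to which the prenyl ether is inert; argon protects the flavonolate from air oxidation.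

**Compound list**

1 | methyl 3,5-dihydroxy-4-methoxybenzoate | COC(=O)c1cc(O)c(OC)c(O)c1 | starting material
2 | methyl 4-methoxy-3,5-bis(methoxymethoxy)benzoate | COCOc1cc(C(=O)OC)cc(OCOC)c1OC | intermediate
3 | [4-methoxy-3,5-bis(methoxymethoxy)phenyl]methanol | COCOc1cc(CO)cc(OCOC)c1OC | intermediate
4 | 4-methoxy-3,5-bis(methoxymethoxy)benzaldehyde | COCOc1cc(C=O)cc(OCOC)c1OC | intermediate
5 | 4-methoxy-3,5-bis(methoxymethoxy)phenyl formate (formed in the flask) | COCOc1cc(OC=O)cc(OCOC)c1OC | intermediate
6 | 4-methoxy-3,5-bis(methoxymethoxy)phenol | COCOc1cc(O)cc(OCOC)c1OC | intermediate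
7 | 5-(benzyloxy)-2-methoxy-1,3-bis(methoxymethoxy)benzene | COCOc1cc(OCc2ccccc2)cc(OCOC)c1OC | intermediate
8 | 2-(benzyloxy)-N-methoxy-N-methylacetamide | CON(C)C(=O)COCc1ccccc1 | starting material
9 | [6-(benzyloxy)-3-methoxy-2,4-bis(methoxymethoxy)phenyl]lithium (formed in the flask) | [Li]c1c(OCc2ccccc2)cc(OCOC)c(OC)c1OCOC | intermediate
10 | 2-(benzyloxy)-1-[6-(benzyloxy)-3-methoxy-2,4-bis(methoxymethoxy)phenyl]ethan-1-one | O=C(COCc1ccccc1)c1c(OCc2ccccc2)cc(OCOC)c(OC)c1OCOC | intermediate
11 | 2-hydroxy-1-[6-hydroxy-3-methoxy-2,4-bis(methoxymethoxy)phenyl]ethan-1-one | O=C(CO)c1c(O)cc(OCOC)c(OC)c1OCOC | intermediate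
12 | methyl 4-hydroxybenzoate | COC(=O)c1ccc(O)cc1 | starting material
13 | 1-bromo-3-methylbut-2-ene | CC(C)=CCBr | starting material
14 | methyl 4-(3-methylbut-2-enyloxy)benzoate | COC(=O)c1ccc(OCC=C(C)C)cc1 | intermediate
15 | 4-(3-methylbut-2-enyloxy)benzoic acid | OC(=O)c1ccc(OCC=C(C)C)cc1 | intermediate
16 | 4-methoxy-3,5-bis(methoxymethoxy)-2-{2-[4-(3-methylbut-2-enyloxy)benzoyloxy]acetyl}phenyl 4-(3-methylbut-2-enyloxy)benzoate | COCOc1cc(OC(=O)c2ccc(OCC=C(C)C)cc2)c(C(=O)COC(=O)c2ccc(OCC=C(C)C)cc2)c(OCOC)c1OC | intermediate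
17 | 1-[6-hydroxy-3-methoxy-2,4-bis(methoxymethoxy)phenyl]-3-[4-(3-methylbut-2-enyloxy)phenyl]-1,3-dioxopropan-2-yl 4-(3-methylbut-2-enyloxy)benzoate (racemic, formed in the flask) | COCOc1cc(O)c(C(=O)C(OC(=O)c2ccc(OCC=C(C)C)cc2)C(=O)c2ccc(OCC=C(C)C)cc2)c(OCOC)c1OC | intermediate
18 | 2-hydroxy-6-methoxy-5,7-bis(methoxymethoxy)-2-[4-(3-methylbut-2-enyloxy)phenyl]-4-oxochroman-3-yl 4-(3-methylbut-2-enyloxy)benzoate (racemic diastereomer mixture, formed in the flask) | COCOc1cc2OC(O)(c3ccc(OCC=C(C)C)cc3)C(OC(=O)c3ccc(OCC=C(C)C)cc3)C(=O)c2c(OCOC)c1OC | intermediate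
19 | 6-methoxy-5,7-bis(methoxymethoxy)-2-[4-(3-methylbut-2-enyloxy)phenyl]-4-oxo-4H-chromen-3-yl 4-(3-methylbut-2-enyloxy)benzoate | COCOc1cc2oc(-c3ccc(OCC=C(C)C)cc3)c(OC(=O)c3ccc(OCC=C(C)C)cc3)c(=O)c2c(OCOC)c1OC | intermediate
20 | 6-methoxy-2-[4-(3-methylbut-2-enyloxy)phenyl]-4-oxo-5,7-bis(trimethylsilyloxy)-4H-chromen-3-yl 4-(3-methylbut-2-enyloxy)benzoate (formed in the flask) | COc1c(O[Si](C)(C)C)cc2oc(-c3ccc(OCC=C(C)C)cc3)c(OC(=O)c3ccc(OCC=C(C)C)cc3)c(=O)c2c1O[Si](C)(C)C | intermediate
21 | 5,7-dihydroxy-6-methoxy-2-[4-(3-methylbut-2-enyloxy)phenyl]-4-oxo-4H-chromen-3-yl 4-(3-methylbut-2-enyloxy)benzoate | COc1c(O)cc2oc(-c3ccc(OCC=C(C)C)cc3)c(OC(=O)c3ccc(OCC=C(C)C)cc3)c(=O)c2c1O | intermediate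
22 | 3,5,7-trihydroxy-6-methoxy-2-[4-(3-methylbut-2-enyloxy)phenyl]-4H-chromen-4-one | COc1c(O)cc2oc(-c3ccc(OCC=C(C)C)cc3)c(O)c(=O)c2c1O | target

**Step count and risks**

Total: 13 steps. The longest linear sequence is 11 steps (steps 1–7 and 10–13, from 1 to 22); steps 8 and 9 make the ring B acid 15 in a short side branch.

Steps most likely to fail:

1. Step 11. The acyl groups may shuttle between O1, O3 and the enolate oxygen instead of transferring to carbon, and ring closure or dehydration may stall, so that a mixture of open and closed, acylated and deacylated material results. The fallback sets out from 16. The more reactive phenolic ester is removed selectively by aminolysis (pyrrolidine, THF, 0 °C) to give 2-[6-hydroxy-3-methoxy-2,4-bis(methoxymethoxy)phenyl]-2-oxoethyl 4-(3-methylbut-2-enyloxy)benzoate F1. Acid 15 is converted under neutral conditions (1-chloro-N,N,2-trimethylprop-1-en-1-amine, CH2Cl2, 0 °C) into 4-(3-methylbut-2-enyloxy)benzoyl chloride F2. The phenoxide–enolate dianion of F1 (LiN(SiMe3)2, 3 equiv, THF, −78 °C) is then aroylated intermolecularly with F2, the known direct acylation of lithium polyanions of ortho-hydroxyaryl ketones. This comes back to the route at diketone 17, which the acetic acid stage of step 11 closes to 19.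

2. Step 6. Deprotonation at the benzylic CH2 of the benzyl ether (followed by Wittig rearrangement), or incomplete ring metalation, may compete with the desired ortho-lithiation. The fallback sets out from 7. Electrophilic bromination (N-bromosuccinimide, MeCN, 0 °C) at one of the two equivalent, strongly activated ring positions gives 1-(benzyloxy)-2-bromo-4-methoxy-3,5-bis(methoxymethoxy)benzene F3. Bromine–lithium exchange with n-BuLi in THF at −78 °C, which is far faster than any deprotonation, then generates the same aryllithium, so the fallback comes back at 9 and continues with amide 8 to 10.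

3. Step 12. The silyl triflate may ionise the prenyl ethers, or exchange at the electron-poor 7-O-acetal may stay incomplete. The fallback sets out from 11 and forms the prenyl groups only after the acetals are gone.
   - Double Steglich esterification with the catalogue compound 4-(prop-2-enyloxy)benzoic acid gives 4-methoxy-3,5-bis(methoxymethoxy)-2-{2-[4-(prop-2-enyloxy)benzoyloxy]acetyl}phenyl 4-(prop-2-enyloxy)benzoate F4.
   - The conditions of step 11 carry F4 through 1-[6-hydroxy-3-methoxy-2,4-bis(methoxymethoxy)phenyl]-1,3-dioxo-3-[4-(prop-2-enyloxy)phenyl]propan-2-yl 4-(prop-2-enyloxy)benzoate F5 and 2-hydroxy-6-methoxy-5,7-bis(methoxymethoxy)-4-oxo-2-[4-(prop-2-enyloxy)phenyl]chroman-3-yl 4-(prop-2-enyloxy)benzoate F6 to 6-methoxy-5,7-bis(methoxymethoxy)-4-oxo-2-[4-(prop-2-enyloxy)phenyl]-4H-chromen-3-yl 4-(prop-2-enyloxy)benzoate F7.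
   - Simple allyl aryl ethers do not ionise in dilute acid, so the MOM groups can be removed with HCl in MeOH at 40 °C to give 5,7-dihydroxy-6-methoxy-4-oxo-2-[4-(prop-2-enyloxy)phenyl]-4H-chromen-3-yl 4-(prop-2-enyloxy)benzoate F8.
   - Double cross-metathesis with 2-methyl-2-butene (second-generation Grubbs catalyst, CH2Cl2, 40 °C) then turns both allyl ethers into prenyl ethers. The fallback comes back to the route at 21, ready for step 13.

**Further compounds**

F1 | step 11 | 2-[6-hydroxy-3-methoxy-2,4-bis(methoxymethoxy)phenyl]-2-oxoethyl 4-(3-methylbut-2-enyloxy)benzoate | COCOc1cc(O)c(C(=O)COC(=O)c2ccc(OCC=C(C)C)cc2)c(OCOC)c1OC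
F2 | step 11 | 4-(3-methylbut-2-enyloxy)benzoyl chloride | ClC(=O)c1ccc(OCC=C(C)C)cc1
F3 | step 6 | 1-(benzyloxy)-2-bromo-4-methoxy-3,5-bis(methoxymethoxy)benzene | Brc1c(OCc2ccccc2)cc(OCOC)c(OC)c1OCOC
F4 | step 12 | 4-methoxy-3,5-bis(methoxymethoxy)-2-{2-[4-(prop-2-enyloxy)benzoyloxy]acetyl}phenyl 4-(prop-2-enyloxy)benzoate | COCOc1cc(OC(=O)c2ccc(OCC=C)cc2)c(C(=O)COC(=O)c2ccc(OCC=C)cc2)c(OCOC)c1OC
F5 | step 12 | 1-[6-hydroxy-3-methoxy-2,4-bis(methoxymethoxy)phenyl]-1,3-dioxo-3-[4-(prop-2-enyloxy)phenyl]propan-2-yl 4-(prop-2-enyloxy)benzoate (racemic, formed in the flask) | COCOc1cc(O)c(C(=O)C(OC(=O)c2ccc(OCC=C)cc2)C(=O)c2ccc(OCC=C)cc2)c(OCOC)c1OC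
F6 | step 12 | 2-hydroxy-6-methoxy-5,7-bis(methoxymethoxy)-4-oxo-2-[4-(prop-2-enyloxy)phenyl]chroman-3-yl 4-(prop-2-enyloxy)benzoate (racemic diastereomer mixture, formed in the flask) | COCOc1cc2OC(O)(c3ccc(OCC=C)cc3)C(OC(=O)c3ccc(OCC=C)cc3)C(=O)c2c(OCOC)c1OC
F7 | step 12 | 6-methoxy-5,7-bis(methoxymethoxy)-4-oxo-2-[4-(prop-2-enyloxy)phenyl]-4H-chromen-3-yl 4-(prop-2-enyloxy)benzoate | COCOc1cc2oc(-c3ccc(OCC=C)cc3)c(OC(=O)c3ccc(OCC=C)cc3)c(=O)c2c(OCOC)c1OC
F8 | step 12 | 5,7-dihydroxy-6-methoxy-4-oxo-2-[4-(prop-2-enyloxy)phenyl]-4H-chromen-3-yl 4-(prop-2-enyloxy)benzoate | COc1c(O)cc2oc(-c3ccc(OCC=C)cc3)c(OC(=O)c3ccc(OCC=C)cc3)c(=O)c2c1O
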